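## The problem

Quercetin 3,4',7-tris(hydrogen sulfate) **17** is a flavonol. A phloroglucinol-type benzo ring A is fused through C4a–C8a to the 4-pyranone ring C, and the catechol ring B is attached at C2. The molecule has no stereocentre, so any stereocentre created on the way is transient and needs no control. The real task is to tell five similar oxygens apart: O3, O7 and O4' carry sulfate, while O5 and O3' stay free. O5 is hydrogen-bonded to the C4 carbonyl and is the least reactive of the five, so it can be left open during sulfation. O3' sits beside O4' on the same catechol, so it must be marked from the first step by a group that later comes off without acid or strong base. Aryl sulfate monoesters are ionic, awkward to purify and cleaved by acid, so they must be installed second to last, and only a neutral hydrogenolysis may follow. The enabling feature lies in ring C: C3 (enol oxygen) and C4 (carbonyl) together form an enolised 1,2-dione, one oxidation level above an acyloin. Both carbons can therefore begin as aldehyde carbons, and the C3–C4 bond can be made by umpolung of one of them once O1–C2 and C2–C1' are in place.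

## Retrosynthesis

**Sulfates and the last benzyl group (17 ⇒ 16 ⇒ 15 ⇒ 14).** Three O–S bonds and the O3'–benzyl bond are cut. The sulfates go on last because they would not survive hydride, oxidation or acid steps; carrying masked sulfate diesters through the route would put extra groups on the weakest bonds. The precursor, 3'-O-benzylquercetin **14**, is neutral and can be chromatographed. The forward steps must sulfate O3, O7 and O4' while leaving the chelated O5, then remove benzyl by hydrogenolysis without touching the O–S bonds or C2=C3. A proton exchange converts the ammonium salt **16** into the acid form **17**.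

**Acetals and oxidation level (14 ⇒ 13 ⇒ 12 ⇒ 11).** Three methoxymethyl (MOM) acetal bonds are cut, and two hydrogens are added back at C2 and C3. One acid-labile group on O5, O7 and O4' lets all three be released together while the benzyl ether stays. O3 needs no protecting group because the ring closure delivers it as a free hydroxyl. Going forward, oxidation of the C3 carbinol of dihydroflavonol **11** gives the dione **12**, which enolises to the aromatic pyranone **13**.

**Key disconnection (11 ⇒ 10): C3–C4.** The neighbouring cuts are less attractive here. Cutting C4–C4a needs a strongly acidic acylation. Cutting C2–C3 leads to chalcone chemistry, which tends to give aurones when ring A carries an oxygen next to the acyl group. The C3–C4 cut is the only one that uses the acyloin pattern directly and forms the 3-hydroxyl under neutral, catalytic conditions. The precursor dialdehyde **10** has no ring C. The forward reaction requires the ring A aldehyde to act as the acyl anion donor and the tether aldehyde as the acceptor.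

**Aldehyde level of the tether (10 ⇒ 9 ⇒ 8).** No skeletal bond is cut. An ester cannot be reduced to an aldehyde beside a free aryl aldehyde, so both carbonyls of ester aldehyde **8** are reduced to diol **9** and both alcohols are reoxidised. This costs two steps but uses only routine reactions.

**O1–C2 (8 ⇒ 7 + 2).** The sp3 C–O bond is cut, not the aryl C8a–O bond, because the electron-rich ring A does not undergo nucleophilic aromatic substitution. Mandelate **7** is a secondary, ester-activated benzylic alcohol, and phenol **2** is an acidic, chelated phenol, so a Mitsunobu coupling fits. The two fragments are of similar size, which makes the route convergent.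

**C2–C1' and the fragment protecting groups (7 ⇒ 6 ⇒ 5 ⇒ 3 + 4; 2 ⇒ 1).** The bond between ring B and C2 is cut back to 2-(benzyloxy)phenol **3** and glyoxylic acid **4**. The free phenol that directs the hydroxyalkylation to its para position becomes O4', and the benzyl ether already present becomes O3'. Catechol differentiation therefore comes with the starting material. A 3,4-dihydroxyphenylacetic acid start would need two nearly equivalent hydroxyls to be told apart and the benzylic carbon to be functionalised afterwards. Ring A comes from 2,4,6-trihydroxybenzaldehyde **1** by double MOM protection, which leaves the chelated hydroxyl free as the Mitsunobu nucleophile.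

## Roads not taken

**Alternative 1: ring C closed at C4–C4a by intramolecular acylation.** The cut is C4–C4a. In the forward step the activated carboxyl group of the cinnamic acid (E)-2-(allyloxy)-3-[4-(allyloxy)-3-(benzyloxy)phenyl]-3-[3,5-bis(allyloxy)phenoxy]prop-2-enoic acid A2 acylates an ortho carbon of its own aryl ether ring. This gives 3,5,7,4'-tetra-O-allyl-3'-O-benzylquercetin A1.
- Merits: the nucleophilic ring is symmetric and strongly activated, so there is no regiochemical question. The chromenone forms at its final oxidation level with O3 in place. Deallylation of A1 would give tetraol **14**, so the endgame would be the same.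
- Weak points: A2 is a fully substituted enol ether whose carboxyl group must lie cis to the aryloxy group, and building it with that geometry takes several steps. The acid activation needed for ring closure also threatens the enol ether and the allyl aryl ethers.
- Comparison: this road is better in oxidation-state economy. It needs neither the reduction/oxidation pair of steps 6 and 7 nor the dehydrogenation of step 9, and it avoids a labile dialdehyde. Against that, the chosen plan uses only simple, geometry-free intermediates, closes the ring under neutral conditions, and produces O3 as the only free hydroxyl without a separate protecting group.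

**Alternative 2: ring A built onto a preformed pyranone by a ketene–alkyne benzannulation.** The cuts are C5–C6, C7–C8 and C4a–C5. Kojic acid A4 would be elaborated to the diazoketone 2-diazo-1-{6-[3-(benzyloxy)-4-(methoxymethoxy)phenyl]-5-(methoxymethoxy)-4-oxo-4H-pyran-2-yl}ethan-1-one A5. Wolff rearrangement of A5 in the presence of a silyl ynol ether would give a ketene, which would undergo [2+2] addition, four-electron ring opening and six-electron ring closure. The product would be 3'-O-benzyl-3,4'-di-O-(methoxymethyl)-7-O-(triisopropylsilyl)quercetin A3.
- Merits: the ring A pattern is fixed by the mechanism, O5 emerges free and O7 separately addressable, and removal of the acetals and the silyl group would also lead to **14**.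
- Weak points: the strategic step is spent on ring A, the one part of the target that can be bought with all three oxygens in place. Reaching A5 from A4 needs arylation of the pyranone, protection, oxidation of the hydroxymethyl group and a diazomethane homologation before the key step. The silyl/acetal distinction between O7 and O3/O4' is also finer than the target requires, since all three receive the same sulfate.
- Comparison: this road is more general for unsymmetrical ring A patterns, but for this target it is clearly longer in front of the key step. The chosen plan obtains ring A in one step from **1**.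

**Alternative 3: ortho-quinone methide cycloaddition, flavan oxidised late.** The cuts are C3–C4 and O1–C2. A 4-methoxy ortho-quinone methide generated from a ring A salicylaldehyde derivative would add to the enol acetate 2-[4-(allyloxy)-3-(benzyloxy)phenyl]ethenyl acetate A7 in a formal [4+2] reaction. The product would be 7-(allyloxy)-2-[4-(allyloxy)-3-(benzyloxy)phenyl]-5-(benzyloxy)-4-methoxychroman-3-yl acetate A6.
- Merits: two bonds and ring C form in one convergent step from two fragments. This is better than the chosen plan, which needs four steps (5 to 8) for the same result.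
- Weak points: the regiochemistry depends on the para-alkoxyphenyl group outweighing the opposing polarisation of the acetoxy group. The electron-rich quinone methide can oligomerise. A6 is a chroman with C4 at the alcohol level and C2–C3 saturated, so reaching the flavonol needs deacetylation, conversion of the C4 methyl ether to a ketone and dehydrogenation, a four-electron oxidation on an electron-rich system.
- Comparison: the chosen plan gives up that convergence. In return its cyclisation product **11** is one two-electron oxidation from the flavonol and already carries a free O3.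

Key step: step 8

Assumption: the target is drawn as the free tris(hydrogen sulfate). Aryl hydrogen sulfates are strong acids normally kept as salts, so the last step ends with a cold proton exchange on a sulfonic acid resin, and salt **16** is the storable form.

## Steps

Step 1
Reactants: 1 2,4,6-trihydroxybenzaldehyde
Product: 2 2-hydroxy-4,6-bis(methoxymethoxy)benzaldehyde
Conditions: MOMCl (2.1 equiv), i-Pr2NEt, CH2Cl2, 0 °C to rt
Reagents that add atoms: chloromethyl methyl ether, COCCl
Why: Phenol O-alkylation (acetal protection); after two hydroxyls have reacted, the remaining ortho hydroxyl is locked in a hydrogen bond to the aldehyde and is much less nucleophilic, so the reaction should stop at the bis-ether.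

Step 2
Reactants: 3 2-(benzyloxy)phenol; 4 glyoxylic acid
Product: 5 2-[3-(benzyloxy)-4-hydroxyphenyl]-2-hydroxyacetic acid (racemic)
Conditions: 4 (50% aq.), 3 (1.5 equiv), NaOH, H2O, 0 °C to rt; then HCl to pH 2
Reagents that add atoms: none
Why: Electrophilic hydroxyalkylation of a phenoxide by glyoxylate in aqueous alkali, the reaction type used to make 4-hydroxy-3-alkoxymandelic acids; the phenoxide directs para, the ether oxygen is the weaker director, and excess phenol suppresses double addition. The stereocentre is formed racemic and is not needed later.

Step 3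
Reactants: 5 2-[3-(benzyloxy)-4-hydroxyphenyl]-2-hydroxyacetic acid
Product: 6 methyl 2-[3-(benzyloxy)-4-hydroxyphenyl]-2-hydroxyacetate (racemic)
Conditions: MeI, KHCO3, DMF, rt
Reagents that add atoms: iodomethane, CI
Why: SN2 alkylation of the carboxylate; hydrogen carbonate ionises the acid but not the phenol, and avoiding acidic methanol prevents etherification of the para-hydroxybenzylic alcohol.

Step 4
Reactants: 6 methyl 2-[3-(benzyloxy)-4-hydroxyphenyl]-2-hydroxyacetate
Product: 7 methyl 2-[3-(benzyloxy)-4-(methoxymethoxy)phenyl]-2-hydroxyacetate (racemic)
Conditions: MOMCl (1.1 equiv), K2CO3, acetone, 0 °C to rt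
Reagents that add atoms: chloromethyl methyl ether, COCCl
Why: Phenoxide O-alkylation; carbonate deprotonates only the phenol, so the secondary α-hydroxy ester hydroxyl should stay free for the next step.

Step 5
Reactants: 7 methyl 2-[3-(benzyloxy)-4-(methoxymethoxy)phenyl]-2-hydroxyacetate; 2 2-hydroxy-4,6-bis(methoxymethoxy)benzaldehyde
Product: 8 methyl 2-[3-(benzyloxy)-4-(methoxymethoxy)phenyl]-2-[2-formyl-3,5-bis(methoxymethoxy)phenoxy]acetate (racemic)
Conditions: PPh3, DIAD, THF, 0 °C to rt
Reagents that add atoms: none
Why: Mitsunobu reaction; α-hydroxy esters are good alcohol partners and the chelated ortho-formyl phenol (pKa near 8) is acidic enough to protonate the betaine and displace the oxyphosphonium group at the benzylic carbon. This forms O1–C2.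

Step 6
Reactants: 8 methyl 2-[3-(benzyloxy)-4-(methoxymethoxy)phenyl]-2-[2-formyl-3,5-bis(methoxymethoxy)phenoxy]acetate
Product: 9 2-[3-(benzyloxy)-4-(methoxymethoxy)phenyl]-2-[2-(hydroxymethyl)-3,5-bis(methoxymethoxy)phenoxy]ethan-1-ol (racemic)
Conditions: LiBH4, THF, 0 °C to rt; aq. NaHCO3 work-up
Reagents that add atoms: none
Why: Hydride reduction of the aryl aldehyde and of the α-aryloxy-activated methyl ester; acetals and the benzyl ether are inert, and a non-acidic work-up protects the electron-rich benzylic alcohol.

Step 7
Reactants: 9 2-[3-(benzyloxy)-4-(methoxymethoxy)phenyl]-2-[2-(hydroxymethyl)-3,5-bis(methoxymethoxy)phenoxy]ethan-1-ol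
Product: 10 2-{1-[3-(benzyloxy)-4-(methoxymethoxy)phenyl]-2-oxoethoxy}-4,6-bis(methoxymethoxy)benzaldehyde (racemic)
Conditions: Dess–Martin periodinane (2.4 equiv), pyridine, CH2Cl2, 0 °C to rt; used crude
Reagents that add atoms: none
Why: Dess–Martin oxidation of both primary alcohols; it stops at the aldehyde and the buffered, non-basic medium spares the enolisable α-aryl-α-aryloxy aldehyde, which is carried on without chromatography.

Step 8
Reactants: 10 2-{1-[3-(benzyloxy)-4-(methoxymethoxy)phenyl]-2-oxoethoxy}-4,6-bis(methoxymethoxy)benzaldehyde
Product: 11 2-[3-(benzyloxy)-4-(methoxymethoxy)phenyl]-3-hydroxy-5,7-bis(methoxymethoxy)chroman-4-one (racemic, mixture of 2,3-cis and 2,3-trans isomers)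
Conditions: 2-(pentafluorophenyl)-6,7-dihydro-5H-pyrrolo[2,1-c][1,2,4]triazol-2-ium tetrafluoroborate (15 mol%), i-Pr2NEt (15 mol%), degassed toluene, argon, rt
Reagents that add atoms: none
Why: The triazolylidene released from the salt by the amine adds to the ring A aldehyde, and proton transfer gives the enaminol, an acyl anion equivalent at the future C4. This carbon attacks the tether aldehyde (the future C3) through a six-membered transition state, a 6-exo-trig closure of ring C, and the resulting alkoxide expels the carbene to give acyloin 11. The closest known reaction is the carbene-catalysed intramolecular crossed benzoin of salicylaldehyde-derived keto aldehydes to 3-hydroxychroman-4-ones; here the acceptor is an aldehyde, which is more electrophilic than a ketone. The new C3 stereocentre forms under the influence of C2 and can equilibrate through the C3–C4 ene-diol, so the 2,3-trans isomer with both substituents equatorial should dominate, but no control is needed because step 9 makes C2 and C3 planar. The selectivity that matters is which aldehyde becomes the donor: an enaminol on the tether aldehyde would have the ring A aryloxide as a β-leaving group and could collapse to an arylacetate ester by internal redox. The substrate is arranged against this, since the tether aldehyde is α,α-disubstituted and slow to form an enaminol, while the ring A aldehyde has only a small methoxymethoxy group beside it (the reason this group is used at O5 in place of benzyl) and gives a conjugated enaminol. A catalytic amount of a hindered amine keeps enolisation at C2, and the 5-exo aldol it would permit, reversible, and excluding air prevents oxidation of the enaminol to the acid.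

Step 9
Reactants: 11 2-[3-(benzyloxy)-4-(methoxymethoxy)phenyl]-3-hydroxy-5,7-bis(methoxymethoxy)chroman-4-one
Product: 13 2-[3-(benzyloxy)-4-(methoxymethoxy)phenyl]-3-hydroxy-5,7-bis(methoxymethoxy)-4H-chromen-4-one, via chromane-3,4-dione 12 (not isolated)
Conditions: Dess–Martin periodinane (1.2 equiv), pyridine, CH2Cl2, 0 °C to rt
Reagents that add atoms: none
Why: Oxidation of an α-ketol to a 1,2-dione; dione 12 has an acidic benzylic C2–H next to the C3 carbonyl and O1 and should enolise at once to the aromatic 3-hydroxy-4-pyranone, erasing both stereocentres. Any 4-hydroxy-3-one regioisomer from step 8 gives the same dione.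

Step 10
Reactants: 13 2-[3-(benzyloxy)-4-(methoxymethoxy)phenyl]-3-hydroxy-5,7-bis(methoxymethoxy)-4H-chromen-4-one
Product: 14 2-[3-(benzyloxy)-4-hydroxyphenyl]-3,5,7-trihydroxy-4H-chromen-4-one (3'-O-benzylquercetin)
Conditions: HCl (aq., cat.), MeOH/THF, 50 °C
Reagents that add atoms: none
Why: Acid-catalysed acetal exchange with methanol removes the three methoxymethyl groups; the benzyl ether and the flavonol core are stable to dilute acid.

Step 11
Reactants: 14 2-[3-(benzyloxy)-4-hydroxyphenyl]-3,5,7-trihydroxy-4H-chromen-4-one
Product: 15 tris(triethylammonium) 3'-O-benzylquercetin 3,4',7-trisulfate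
Conditions: SO3·NEt3 (6–9 equiv), DMF, rt to 40 °C; size-exclusion or reversed-phase purification
Reagents that add atoms: sulfur trioxide–triethylamine complex, CC[N+](CC)(CC)S(=O)(=O)[O-]
Why: O-sulfonation of phenolic and enolic hydroxyls by an amine–sulfur trioxide complex; O5 is held in a hydrogen bond to the C4 carbonyl and is not sulfated under these mild conditions, and O3' is blocked by benzyl, so only O3, O7 and O4' should react.

Step 12
Reactants: 15 tris(triethylammonium) 3'-O-benzylquercetin 3,4',7-trisulfate
Product: 17 quercetin 3,4',7-tris(hydrogen sulfate), via tris(triethylammonium) quercetin 3,4',7-trisulfate 16 (not isolated)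
Conditions: H2 (1 atm), Pd/C, MeOH/H2O, rt; filter; sulfonic acid resin (H+ form), H2O, 0 °C; freeze-dry
Reagents that add atoms: none
Why: Hydrogenolysis of the benzyl aryl ether; aryl sulfate anions and the chromenone double bond are inert to hydrogen over palladium at ambient pressure, and cold cation exchange replaces triethylammonium by protons.

## Compound list

1 | 2,4,6-trihydroxybenzaldehyde | O=Cc1c(O)cc(O)cc1O | starting material
2 | 2-hydroxy-4,6-bis(methoxymethoxy)benzaldehyde | O=Cc1c(O)cc(OCOC)cc1OCOC | intermediate
3 | 2-(benzyloxy)phenol | Oc1ccccc1OCc1ccccc1 | starting material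
4 | glyoxylic acid | O=CC(=O)O | starting material
5 | 2-[3-(benzyloxy)-4-hydroxyphenyl]-2-hydroxyacetic acid (racemic) | OC(C(=O)O)c1ccc(O)c(OCc2ccccc2)c1 | intermediate
6 | methyl 2-[3-(benzyloxy)-4-hydroxyphenyl]-2-hydroxyacetate (racemic) | COC(=O)C(O)c1ccc(O)c(OCc2ccccc2)c1 | intermediate
7 | methyl 2-[3-(benzyloxy)-4-(methoxymethoxy)phenyl]-2-hydroxyacetate (racemic) | COC(=O)C(O)c1ccc(OCOC)c(OCc2ccccc2)c1 | intermediate
8 | methyl 2-[3-(benzyloxy)-4-(methoxymethoxy)phenyl]-2-[2-formyl-3,5-bis(methoxymethoxy)phenoxy]acetate (racemic) | COC(=O)C(Oc1cc(OCOC)cc(OCOC)c1C=O)c1ccc(OCOC)c(OCc2ccccc2)c1 | intermediate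
9 | 2-[3-(benzyloxy)-4-(methoxymethoxy)phenyl]-2-[2-(hydroxymethyl)-3,5-bis(methoxymethoxy)phenoxy]ethan-1-ol (racemic) | OCC(Oc1cc(OCOC)cc(OCOC)c1CO)c1ccc(OCOC)c(OCc2ccccc2)c1 | intermediate
10 | 2-{1-[3-(benzyloxy)-4-(methoxymethoxy)phenyl]-2-oxoethoxy}-4,6-bis(methoxymethoxy)benzaldehyde (racemic) | O=CC(Oc1cc(OCOC)cc(OCOC)c1C=O)c1ccc(OCOC)c(OCc2ccccc2)c1 | intermediate
11 | 2-[3-(benzyloxy)-4-(methoxymethoxy)phenyl]-3-hydroxy-5,7-bis(methoxymethoxy)chroman-4-one (racemic, 2,3-cis/trans mixture) | O=C1c2c(OCOC)cc(OCOC)cc2OC(c2ccc(OCOC)c(OCc3ccccc3)c2)C1O | intermediate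
12 | 2-[3-(benzyloxy)-4-(methoxymethoxy)phenyl]-5,7-bis(methoxymethoxy)chromane-3,4-dione (racemic) | O=C1C(=O)c2c(OCOC)cc(OCOC)cc2OC1c1ccc(OCOC)c(OCc2ccccc2)c1 | intermediate
13 | 2-[3-(benzyloxy)-4-(methoxymethoxy)phenyl]-3-hydroxy-5,7-bis(methoxymethoxy)-4H-chromen-4-one | O=c1c(O)c(-c2ccc(OCOC)c(OCc3ccccc3)c2)oc2cc(OCOC)cc(OCOC)c12 | intermediate
14 | 2-[3-(benzyloxy)-4-hydroxyphenyl]-3,5,7-trihydroxy-4H-chromen-4-one (3'-O-benzylquercetin) | O=c1c(O)c(-c2ccc(O)c(OCc3ccccc3)c2)oc2cc(O)cc(O)c12 | intermediate
15 | tris(triethylammonium) 3'-O-benzylquercetin 3,4',7-trisulfate | O=c1c(OS(=O)(=O)[O-])c(-c2ccc(OS(=O)(=O)[O-])c(OCc3ccccc3)c2)oc2cc(OS(=O)(=O)[O-])cc(O)c12.CC[NH+](CC)CC.CC[NH+](CC)CC.CC[NH+](CC)CC | intermediate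
16 | tris(triethylammonium) quercetin 3,4',7-trisulfate | O=c1c(OS(=O)(=O)[O-])c(-c2ccc(OS(=O)(=O)[O-])c(O)c2)oc2cc(OS(=O)(=O)[O-])cc(O)c12.CC[NH+](CC)CC.CC[NH+](CC)CC.CC[NH+](CC)CC | intermediate
17 | quercetin 3,4',7-tris(hydrogen sulfate) | O=c1c(OS(=O)(=O)O)c(-c2ccc(OS(=O)(=O)O)c(O)c2)oc2cc(OS(=O)(=O)O)cc(O)c12 | target

## Step count and least certain steps

Total: 12 steps. Longest linear sequence: 11 steps (steps 2 to 12, from **3** and **4**); step 1 is a one-step side branch.

**Step 8 (key step).** The most likely failure is the wrong aldehyde acting as donor. The carbene would add to the tether aldehyde and the enaminol would expel the ring A aryloxide, giving an arylacetate ester by internal redox. Alternatively, the doubly ortho-substituted ring A aldehyde may be too slow to form its enaminol, leaving time for reversible aldol chemistry at C2. The fallback makes the same C3–C4 bond reductively. Starting from **10**, samarium diiodide (divalent samarium, THF/t-BuOH, −78 °C) reduces the more easily reduced aryl aldehyde to its ketyl, which adds to the tether aldehyde. This pinacol cyclisation gives 2-[3-(benzyloxy)-4-(methoxymethoxy)phenyl]-5,7-bis(methoxymethoxy)chromane-3,4-diol F1. A double Swern oxidation (DMSO, (COCl)2, NEt3) takes the diol to dione **12**, which enolises, and the route is rejoined at **13**.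

**Step 7.** The α-aryl-α-aryloxy aldehyde enolises easily, so over-oxidation at C2 through the enol, or ionisation of the electron-rich benzylic alcohol of **9** before it is oxidised, could erode the material. The fallback avoids the diol and any oxidant. Starting from **8**, the ester is saponified (LiOH, THF/H2O) to 2-[3-(benzyloxy)-4-(methoxymethoxy)phenyl]-2-[2-formyl-3,5-bis(methoxymethoxy)phenoxy]acetic acid F2. Coupling with ethanethiol (EDC·HCl, DMAP) gives S-ethyl 2-[3-(benzyloxy)-4-(methoxymethoxy)phenyl]-2-[2-formyl-3,5-bis(methoxymethoxy)phenoxy]ethanethioate F3. A Fukuyama reduction (Et3SiH, Pd/C, acetone) then releases the tether aldehyde beside the untouched aryl aldehyde, and the route is rejoined at **10**.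

**Step 5.** The chelated, ortho-substituted phenoxide may attack the oxyphosphonium intermediate too slowly, so that alkylation of the hydrazide or ring C-alkylation of the phloroglucinol-type phenol takes over. The fallback separates activation from displacement. Starting from **7**, an Appel reaction (CBr4, PPh3, CH2Cl2) gives methyl 2-[3-(benzyloxy)-4-(methoxymethoxy)phenyl]-2-bromoacetate F4. This alkylates the potassium phenoxide of **2** (K2CO3, DMF, rt) in a Williamson reaction, and the route is rejoined at **8**.

**Step 9.** Excess periodinane may attack the electron-rich enol of the product and oxidise it further. The fallback reverses the order of deprotection and oxidation and uses the classical dehydrogenation of free dihydroflavonols. Starting from **11**, acid methanolysis gives 2-[3-(benzyloxy)-4-hydroxyphenyl]-3,5,7-trihydroxychroman-4-one F5. Iodine with KOAc in hot acetic acid then removes the C2 and C3 hydrogens, and the route is rejoined at **14**.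

**Step 11.** Sulfation may stop short at the hindered, hydrogen-bonded 3-hydroxyl, or sulfate may be lost by hydrolysis while the polyanionic salt is isolated. The fallback uses neutral, chromatographable sulfate diesters. Starting from **14**, 2,2,2-trichloroethyl chlorosulfate (NEt3, DMAP, THF) gives 3'-O-benzylquercetin 3,4',7-tris(2,2,2-trichloroethyl sulfate) F6. Transfer hydrogenolysis (Pd/C, HCO2NH4, MeOH) removes the three trichloroethyl groups and the benzyl ether together, giving triammonium quercetin 3,4',7-trisulfate F7. Proton exchange on the acid resin rejoins the route at **17**.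

## Further compounds

F1 | step 8 | 2-[3-(benzyloxy)-4-(methoxymethoxy)phenyl]-5,7-bis(methoxymethoxy)chromane-3,4-diol (racemic diastereomer mixture) | OC1c2c(OCOC)cc(OCOC)cc2OC(c2ccc(OCOC)c(OCc3ccccc3)c2)C1O
F2 | step 7 | 2-[3-(benzyloxy)-4-(methoxymethoxy)phenyl]-2-[2-formyl-3,5-bis(methoxymethoxy)phenoxy]acetic acid (racemic) | OC(=O)C(Oc1cc(OCOC)cc(OCOC)c1C=O)c1ccc(OCOC)c(OCc2ccccc2)c1
F3 | step 7 | S-ethyl 2-[3-(benzyloxy)-4-(methoxymethoxy)phenyl]-2-[2-formyl-3,5-bis(methoxymethoxy)phenoxy]ethanethioate (racemic) | CCSC(=O)C(Oc1cc(OCOC)cc(OCOC)c1C=O)c1ccc(OCOC)c(OCc2ccccc2)c1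
F4 | step 5 | methyl 2-[3-(benzyloxy)-4-(methoxymethoxy)phenyl]-2-bromoacetate (racemic) | COC(=O)C(Br)c1ccc(OCOC)c(OCc2ccccc2)c1
F5 | step 9 | 2-[3-(benzyloxy)-4-hydroxyphenyl]-3,5,7-trihydroxychroman-4-one (racemic diastereomer mixture) | O=C1c2c(O)cc(O)cc2OC(c2ccc(O)c(OCc3ccccc3)c2)C1O
F6 | step 11 | 3'-O-benzylquercetin 3,4',7-tris(2,2,2-trichloroethyl sulfate) | O=c1c(OS(=O)(=O)OCC(Cl)(Cl)Cl)c(-c2ccc(OS(=O)(=O)OCC(Cl)(Cl)Cl)c(OCc3ccccc3)c2)oc2cc(OS(=O)(=O)OCC(Cl)(Cl)Cl)cc(O)c12
F7 | step 11 | triammonium quercetin 3,4',7-trisulfate | O=c1c(OS(=O)(=O)[O-])c(-c2ccc(OS(=O)(=O)[O-])c(O)c2)oc2cc(OS(=O)(=O)[O-])cc(O)c12.[NH4+].[NH4+].[NH4+]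
A1 | alternative 1 | 3,5,7,4'-tetra-O-allyl-3'-O-benzylquercetin | O=c1c(OCC=C)c(-c2ccc(OCC=C)c(OCc3ccccc3)c2)oc2cc(OCC=C)cc(OCC=C)c12
A2 | alternative 1 | (E)-2-(allyloxy)-3-[4-(allyloxy)-3-(benzyloxy)phenyl]-3-[3,5-bis(allyloxy)phenoxy]prop-2-enoic acid | OC(=O)/C(OCC=C)=C(\Oc1cc(OCC=C)cc(OCC=C)c1)c1ccc(OCC=C)c(OCc2ccccc2)c1
A3 | alternative 2 | 3'-O-benzyl-3,4'-di-O-(methoxymethyl)-7-O-(triisopropylsilyl)quercetin | O=c1c(OCOC)c(-c2ccc(OCOC)c(OCc3ccccc3)c2)oc2cc(O[Si](C(C)C)(C(C)C)C(C)C)cc(O)c12
A4 | alternative 2 | kojic acid | O=c1cc(CO)occ1O
A5 | alternative 2 | 2-diazo-1-{6-[3-(benzyloxy)-4-(methoxymethoxy)phenyl]-5-(methoxymethoxy)-4-oxo-4H-pyran-2-yl}ethan-1-one | [N-]=[N+]=CC(=O)c1cc(=O)c(OCOC)c(-c2ccc(OCOC)c(OCc3ccccc3)c2)o1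
A6 | alternative 3 | 7-(allyloxy)-2-[4-(allyloxy)-3-(benzyloxy)phenyl]-5-(benzyloxy)-4-methoxychroman-3-yl acetate (racemic diastereomer mixture) | COC1c2c(OCc3ccccc3)cc(OCC=C)cc2OC(c2ccc(OCC=C)c(OCc3ccccc3)c2)C1OC(C)=O
A7 | alternative 3 | 2-[4-(allyloxy)-3-(benzyloxy)phenyl]ethenyl acetate | CC(=O)OC=Cc1ccc(OCC=C)c(OCc2ccccc2)c1
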